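**Retrosynthetic overview**

- The target is reached from its bis(triisopropylsilyl) ether by fluoride desilylation. The only ring is the oxolane O1–C2–C3–C4–C5 (C2 = aryl CH beside the carbinol, C3 = C(CH3)OH, C4 = CH–CH3, C5 = other aryl CH).
- Feature used: the tertiary carbinol C3 (CH3, OH) sits next to the benzylic ether carbon C2. C3 is therefore read as a methyl ketone and C2 as the CH2 of an O1–CH2–aryl ether whose hydrogens are δ to that carbonyl. The C2–C3 bond and the oxolane are formed last, by a Norrish–Yang photocyclisation.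
- The ketone comes from Tsuji–Wacker oxidation of the terminal alkene of an O-benzylated anti homoallylic alcohol; the ether comes from Williamson alkylation with the O-silylvanillyl bromide.
- C4 and C5 are set by an anti-selective asymmetric (E)-crotylboration of O-silylvanillin; aldehyde and bromide both come from vanillin.

Key step: step 7

Remark: the two phenols are carried as triisopropylsilyl ethers, which should withstand the alkoxide of step 5 better than tert-butyldimethylsilyl ethers. The oxolane numbering above is used for all intermediates.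

**Step 1**
Reactants: 1 vanillin
Product: 2 3-methoxy-4-(triisopropylsilyloxy)benzaldehyde
Conditions: i-Pr3SiCl, imidazole, DMF, rt
Reagents that add atoms: chlorotriisopropylsilane, CC(C)[Si](Cl)(C(C)C)C(C)C
Why: Imidazole-promoted O-silylation of the phenol is routine, leaves the aldehyde untouched and installs a silyl ether bulky enough to survive the later alkoxide and work-up conditions.

**Step 2**
Reactants: 2 3-methoxy-4-(triisopropylsilyloxy)benzaldehyde, 3 trans-2-butene
Product: 7 (1R,2R)-1-[3-methoxy-4-(triisopropylsilyloxy)phenyl]-2-methylbut-3-en-1-ol, via (E)-crotylpotassium 4 (not isolated), via (E)-crotyldiisopinocampheylborane 5 (not isolated), via diisopinocampheylborinic ester 6 (not isolated)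
Conditions: 3, KOt-Bu, n-BuLi, THF, −78 to −45 °C; (+)-B-methoxydiisopinocampheylborane [(+)-Ipc2BOMe], −78 °C; BF3·OEt2, −78 °C; 2, −78 °C; NaBO3·4H2O, THF/H2O, rt
Reagents that add atoms: none
Why: Brown crotylboration through a chair Zimmerman–Traxler transition state with the aryl group equatorial, in which the E geometry of 5 gives the anti relationship (C4/C5 of the oxolane) and the isopinocampheyl groups of the (−)-α-pinene series should direct addition to the Re face of the aldehyde, setting C1 as R and C2 as R.

**Step 3**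
Reactants: 2 3-methoxy-4-(triisopropylsilyloxy)benzaldehyde
Product: 8 [3-methoxy-4-(triisopropylsilyloxy)phenyl]methanol
Conditions: NaBH4, MeOH, 0 °C
Reagents that add atoms: none
Why: Borohydride reduction of an aromatic aldehyde is reliable and the aryl triisopropylsilyl ether is stable to NaBH4 in cold methanol.

**Step 4**
Reactants: 8 [3-methoxy-4-(triisopropylsilyloxy)phenyl]methanol
Product: 9 4-(bromomethyl)-2-methoxy-1-(triisopropylsilyloxy)benzene
Conditions: CBr4, PPh3, CH2Cl2, 0 °C
Reagents that add atoms: tetrabromomethane, BrC(Br)(Br)Br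
Why: Appel bromination converts the primary benzylic alcohol into the bromide under neutral conditions that spare the silyl ether, and the electron-rich bromide is used at once in step 5.

**Step 5**
Reactants: 7 (1R,2R)-1-[3-methoxy-4-(triisopropylsilyloxy)phenyl]-2-methylbut-3-en-1-ol, 9 4-(bromomethyl)-2-methoxy-1-(triisopropylsilyloxy)benzene
Product: 11 2-methoxy-4-[(1R,2R)-1-{[3-methoxy-4-(triisopropylsilyloxy)phenyl]methoxy}-2-methylbut-3-en-1-yl]-1-(triisopropylsilyloxy)benzene, via sodium alkoxide 10 (not isolated)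
Conditions: NaH, THF/DMF (4:1), 0 °C; then 9, n-Bu4NI (cat.), 0 °C to rt
Reagents that add atoms: none
Why: Williamson ether synthesis in which the alkoxide 10 displaces halide from the primary benzylic bromide by SN2 (iodide catalysis), installing the O1–C2H2–aryl unit without touching either stereocentre.

**Step 6**
Reactants: 11 2-methoxy-4-[(1R,2R)-1-{[3-methoxy-4-(triisopropylsilyloxy)phenyl]methoxy}-2-methylbut-3-en-1-yl]-1-(triisopropylsilyloxy)benzene
Product: 12 (3S,4R)-4-[3-methoxy-4-(triisopropylsilyloxy)phenyl]-4-{[3-methoxy-4-(triisopropylsilyloxy)phenyl]methoxy}-3-methylbutan-2-one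
Conditions: PdCl2 (10 mol%), CuCl (1 equiv), O2 (1 atm), DMF/H2O (7:1), rt
Reagents that add atoms: water, O
Why: Tsuji–Wacker oxidation, in which Markovnikov hydroxypalladation of the monosubstituted alkene by divalent palladium and water, β-hydride elimination and tautomerisation give the methyl ketone (C3 of the oxolane) while CuCl/O2 turns the palladium over, under near-neutral conditions that should not enolise C4.

**Step 7**
Reactants: 12 (3S,4R)-4-[3-methoxy-4-(triisopropylsilyloxy)phenyl]-4-{[3-methoxy-4-(triisopropylsilyloxy)phenyl]methoxy}-3-methylbutan-2-one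
Product: 14 (2R,3S,4S,5R)-2,5-bis[3-methoxy-4-(triisopropylsilyloxy)phenyl]-3,4-dimethyloxolan-3-ol, via 1,5-biradical 13 (not isolated)
Conditions: hν (medium-pressure Hg lamp, Pyrex filter, λ > 300 nm), degassed MeCN (0.01 M), rt
Reagents that add atoms: none
Why: The n,π* excited C3 carbonyl of 12 has no γ-hydrogen (the γ position is the ether oxygen O1), so it should abstract one of the δ-hydrogens of the O1–C2H2–aryl group through a seven-membered transition state and give the 1,5-biradical 13 (C3 ketyl radical and C2 α-alkoxybenzyl radical). The two radical centres then combine to form the C2–C3 σ bond, closing the oxolane O1–C2–C3–C4–C5 by 1,5-biradical recombination and not by a polar exo or endo closure; the closest known reaction type is the Norrish–Yang photocyclisation of β-alkoxy ketones to oxolan-3-ols. C3 is controlled by the existing C4 centre: in the closing envelope the C3 methyl should take the face opposite the C4 methyl, leaving the smaller hydroxyl cis to it (3S). C2 is set in the same bond formation: the planar benzylic radical should close with its aryl group on the face away from the acetonitrile-solvated hydroxyl, which is the face of the C5 aryl group and gives the 2,5-cis-diaryl arrangement (2R). The step needs δ-hydrogen abstraction to win over α-cleavage, over charge-transfer quenching by the two electron-rich arenes and over absorption of the light by them; the doubly activated (benzylic and α-oxy) C2–H bonds, the absence of any γ-hydrogen and irradiation above 300 nm, where the ketone n→π* band still absorbs and the arenes hardly do, are what should secure it, and closure diastereomers would be removed by chromatography.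

**Step 8**
Reactants: 14 (2R,3S,4S,5R)-2,5-bis[3-methoxy-4-(triisopropylsilyloxy)phenyl]-3,4-dimethyloxolan-3-ol
Product: 15 (2R,3S,4S,5R)-2,5-bis(4-hydroxy-3-methoxyphenyl)-3,4-dimethyloxolan-3-ol (CNP0234919.2)
Conditions: n-Bu4NF, AcOH, THF, 0 °C
Reagents that add atoms: none
Why: Fluoride desilylation cleaves both aryl Si–O bonds, and the acetic acid buffer keeps the liberated phenols protonated so that the para-hydroxybenzylic C–O bonds at C2 and C5 are not opened through a quinone methide and no stereocentre is disturbed.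

**Compound list**

1 | vanillin (4-hydroxy-3-methoxybenzaldehyde) | COc1cc(C=O)ccc1O | starting material
2 | 3-methoxy-4-(triisopropylsilyloxy)benzaldehyde | COc1cc(C=O)ccc1O[Si](C(C)C)(C(C)C)C(C)C | intermediate
3 | trans-2-butene | C/C=C/C | starting material
4 | (E)-crotylpotassium (formed in the flask, not isolated) | [K+].[CH2-]/C=C/C | intermediate
5 | (E)-crotyldiisopinocampheylborane of the (+)-Ipc2BOMe series (formed in the flask, not isolated) | C/C=C/CB([C@H]1C[C@H]2C[C@@H]([C@@H]1C)C2(C)C)[C@H]1C[C@H]2C[C@@H]([C@@H]1C)C2(C)C | intermediate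
6 | diisopinocampheylborinic ester of alcohol 7 (formed in the flask, not isolated) | C=C[C@@H](C)[C@@H](OB([C@H]1C[C@H]2C[C@@H]([C@@H]1C)C2(C)C)[C@H]1C[C@H]2C[C@@H]([C@@H]1C)C2(C)C)c1ccc(O[Si](C(C)C)(C(C)C)C(C)C)c(OC)c1 | intermediate
7 | (1R,2R)-1-[3-methoxy-4-(triisopropylsilyloxy)phenyl]-2-methylbut-3-en-1-ol | C=C[C@@H](C)[C@@H](O)c1ccc(O[Si](C(C)C)(C(C)C)C(C)C)c(OC)c1 | intermediate
8 | [3-methoxy-4-(triisopropylsilyloxy)phenyl]methanol | COc1cc(CO)ccc1O[Si](C(C)C)(C(C)C)C(C)C | intermediate
9 | 4-(bromomethyl)-2-methoxy-1-(triisopropylsilyloxy)benzene | COc1cc(CBr)ccc1O[Si](C(C)C)(C(C)C)C(C)C | intermediate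
10 | sodium alkoxide of 7 (formed in the flask, not isolated) | [Na+].C=C[C@@H](C)[C@@H]([O-])c1ccc(O[Si](C(C)C)(C(C)C)C(C)C)c(OC)c1 | intermediate
11 | 2-methoxy-4-[(1R,2R)-1-{[3-methoxy-4-(triisopropylsilyloxy)phenyl]methoxy}-2-methylbut-3-en-1-yl]-1-(triisopropylsilyloxy)benzene | C=C[C@@H](C)[C@@H](OCc1ccc(O[Si](C(C)C)(C(C)C)C(C)C)c(OC)c1)c1ccc(O[Si](C(C)C)(C(C)C)C(C)C)c(OC)c1 | intermediate
12 | (3S,4R)-4-[3-methoxy-4-(triisopropylsilyloxy)phenyl]-4-{[3-methoxy-4-(triisopropylsilyloxy)phenyl]methoxy}-3-methylbutan-2-one | CC(=O)[C@@H](C)[C@@H](OCc1ccc(O[Si](C(C)C)(C(C)C)C(C)C)c(OC)c1)c1ccc(O[Si](C(C)C)(C(C)C)C(C)C)c(OC)c1 | intermediate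
13 | 1,5-biradical from 12: C3 ketyl radical and C2 α-alkoxybenzyl radical (not isolated) | C[C](O)[C@@H](C)[C@@H](O[CH]c1ccc(O[Si](C(C)C)(C(C)C)C(C)C)c(OC)c1)c1ccc(O[Si](C(C)C)(C(C)C)C(C)C)c(OC)c1 | intermediate
14 | (2R,3S,4S,5R)-2,5-bis[3-methoxy-4-(triisopropylsilyloxy)phenyl]-3,4-dimethyloxolan-3-ol | COc1cc([C@H]2O[C@@H](c3ccc(O[Si](C(C)C)(C(C)C)C(C)C)c(OC)c3)[C@H](C)[C@]2(C)O)ccc1O[Si](C(C)C)(C(C)C)C(C)C | intermediate
15 | (2R,3S,4S,5R)-2,5-bis(4-hydroxy-3-methoxyphenyl)-3,4-dimethyloxolan-3-ol (CNP0234919.2) | COc1cc([C@H]2O[C@@H](c3ccc(O)c(OC)c3)[C@H](C)[C@]2(C)O)ccc1O | target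

**Step count**

Total steps: 8. Longest linear sequence: 7 steps from vanillin (steps 1, 3, 4, 5, 6, 7, 8).

**Steps most likely to fail**

Step 7 (photocyclisation). Three things may go wrong. Charge transfer from the electron-rich arenes (above all the aryl group at C5, β to the carbonyl) may quench the excited ketone, or the arenes may filter the light, so that conversion stalls. The biradical may close on the wrong face at C2 or C3. Hydrogen back-transfer within the biradical through the enol may erode C4.

The fallback closes the ring at O1–C2 instead, by known chemistry. It sets out from aldehyde 2 and comes back at 14.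
- Aldehyde 2 is propargylated anti-selectively with the allenylzinc reagent from (S)-but-3-yn-2-yl methanesulfonate (Pd(OAc)2, PPh3, Et2Zn, THF). This should give (1R,2R)-1-[3-methoxy-4-(triisopropylsilyloxy)phenyl]-2-methylbut-3-yn-1-ol F1.
- Zirconium-catalysed methylalumination of the alkyne (AlMe3, Cp2ZrCl2, CH2Cl2) is followed by palladium-catalysed coupling (Pd(PPh3)4, ZnCl2, THF) with 4-iodo-2-methoxy-1-(triisopropylsilyloxy)benzene F2, itself made from 4-iodo-2-methoxyphenol and chlorotriisopropylsilane. This should give (1R,2R,3E)-1,4-bis[3-methoxy-4-(triisopropylsilyloxy)phenyl]-2,3-dimethylbut-3-en-1-ol F3.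
- Shi epoxidation with the L-fructose-derived ketone (KHSO5, K2CO3 buffer, MeCN/dimethoxymethane, 0 °C) should give (1R,2S)-1-[3-methoxy-4-(triisopropylsilyloxy)phenyl]-2-{(2S,3S)-3-[3-methoxy-4-(triisopropylsilyloxy)phenyl]-2-methyloxiran-2-yl}propan-1-ol F4.
- Catalytic camphorsulfonic acid (CH2Cl2, −20 °C) then lets the C5 hydroxyl open the epoxide at the benzylic carbon C2 (5-endo, inversion at C2). This should give 14, with C2 and C3 fixed by the alkene geometry and the epoxide face instead of by the biradical closure.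

Step 6 (Wacker oxidation). Anti-Markovnikov oxypalladation steered by the ether oxygen may give the aldehyde. Palladium hydride may migrate the alkene and erase C4. Acid may cleave the electron-rich benzylic ether or cause β-elimination of the product.

The fallback sets out from alkene 11 and comes back at ketone 12.
- Buffered epoxidation (mCPBA, NaHCO3, CH2Cl2) should give 2-methoxy-4-[(1R,2S)-1-{[3-methoxy-4-(triisopropylsilyloxy)phenyl]methoxy}-2-(oxiran-2-yl)propyl]-1-(triisopropylsilyloxy)benzene F5 (both oxirane epimers).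
- Hydride opening at the terminal carbon (LiEt3BH, THF, 0 °C) should give (3R,4R)-4-[3-methoxy-4-(triisopropylsilyloxy)phenyl]-4-{[3-methoxy-4-(triisopropylsilyloxy)phenyl]methoxy}-3-methylbutan-2-ol F6 (both C2 epimers).
- Dess–Martin periodinane (NaHCO3, CH2Cl2) oxidises F6 to 12.

Step 5 (Williamson etherification). Alkylation of the hindered secondary alkoxide may be slow. A silyl group may migrate from an aryl oxygen to the alkoxide. The electron-rich bromide may decompose before it is consumed.

The fallback sets out from alcohols 8 and 7 and comes back at ether 11.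
- Alcohol 8 is converted (Cl3CCN, cat. DBU, CH2Cl2, 0 °C) into [3-methoxy-4-(triisopropylsilyloxy)phenyl]methyl 2,2,2-trichloroacetimidate F7.
- F7 alkylates alcohol 7 under mild acid catalysis (cat. camphorsulfonic acid, CH2Cl2, 0 °C) to give 11. The O–C bond is then formed through the stabilised benzylic cation and no base is present.

**Further compounds**

F1 | step 7 | (1R,2R)-1-[3-methoxy-4-(triisopropylsilyloxy)phenyl]-2-methylbut-3-yn-1-ol | C#C[C@@H](C)[C@@H](O)c1ccc(O[Si](C(C)C)(C(C)C)C(C)C)c(OC)c1
F2 | step 7 | 4-iodo-2-methoxy-1-(triisopropylsilyloxy)benzene | COc1cc(I)ccc1O[Si](C(C)C)(C(C)C)C(C)C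
F3 | step 7 | (1R,2R,3E)-1,4-bis[3-methoxy-4-(triisopropylsilyloxy)phenyl]-2,3-dimethylbut-3-en-1-ol | COc1cc(/C=C(\C)[C@@H](C)[C@@H](O)c2ccc(O[Si](C(C)C)(C(C)C)C(C)C)c(OC)c2)ccc1O[Si](C(C)C)(C(C)C)C(C)C
F4 | step 7 | (1R,2S)-1-[3-methoxy-4-(triisopropylsilyloxy)phenyl]-2-{(2S,3S)-3-[3-methoxy-4-(triisopropylsilyloxy)phenyl]-2-methyloxiran-2-yl}propan-1-ol | COc1cc([C@@H]2O[C@@]2(C)[C@@H](C)[C@@H](O)c2ccc(O[Si](C(C)C)(C(C)C)C(C)C)c(OC)c2)ccc1O[Si](C(C)C)(C(C)C)C(C)C
F5 | step 6 | 2-methoxy-4-[(1R,2S)-1-{[3-methoxy-4-(triisopropylsilyloxy)phenyl]methoxy}-2-(oxiran-2-yl)propyl]-1-(triisopropylsilyloxy)benzene (both oxirane epimers) | C1OC1[C@@H](C)[C@@H](OCc1ccc(O[Si](C(C)C)(C(C)C)C(C)C)c(OC)c1)c1ccc(O[Si](C(C)C)(C(C)C)C(C)C)c(OC)c1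
F6 | step 6 | (3R,4R)-4-[3-methoxy-4-(triisopropylsilyloxy)phenyl]-4-{[3-methoxy-4-(triisopropylsilyloxy)phenyl]methoxy}-3-methylbutan-2-ol (both C2 epimers) | CC(O)[C@@H](C)[C@@H](OCc1ccc(O[Si](C(C)C)(C(C)C)C(C)C)c(OC)c1)c1ccc(O[Si](C(C)C)(C(C)C)C(C)C)c(OC)c1
F7 | step 5 | [3-methoxy-4-(triisopropylsilyloxy)phenyl]methyl 2,2,2-trichloroacetimidate | COc1cc(COC(=N)C(Cl)(Cl)Cl)ccc1O[Si](C(C)C)(C(C)C)C(C)C
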